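**Retrosynthetic overview**
- The target is a tridepside (ring A orsellinoyl, ring B central orsellinoyl, ring C 2-O-methylorsellinic acid). The last operations are removal of one silyl ether and global hydrogenolysis of three benzyl groups.
- The strategy rests on ring B (C1'–C6'): C1' (ester carbonyl) and C6' (CH3) are the two alkyne carbons of a but-2-ynoate. C2' (OH), C3' (H), C4' (O-acyl) and C5' (H) are the four carbons of an acetoacetate-derived diene.
- Cutting C1'–C2' and C5'–C6' gives a 1-methoxy-1-silyloxy-3-aroyloxybutadiene that already carries ring A, and the but-2-ynoate ester of the ring C phenol. A Diels–Alder reaction followed by loss of methanol forms ring B.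
- The diene comes from methyl acetoacetate and protected orsellinoyl chloride; the ynoate comes from orsellinic acid and but-2-ynoic acid.
- Ring order: rings A and C are bought as orsellinic acid; ring B is the only ring made, and it is made last, between the two preformed esters.

Key step: step 10

Assumption: enol ester 6 is drawn as the E isomer and diene 7 as the 1E isomer; neither geometry survives into ring B, so any geometric isomer formed would serve equally.

**Route**

Step 1
Reactants: 1 orsellinic acid (2,4-dihydroxy-6-methylbenzoic acid)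
Product: 2 benzyl 2,4-bis(benzyloxy)-6-methylbenzoate
Conditions: BnBr (3.5 equiv), K2CO3, DMF, rt then 60 °C
Reagents that add atoms: benzyl bromide, BrCc1ccccc1
Why: Williamson etherification of both phenols and SN2 esterification of the carboxylate; the carboxylate is alkylated first at room temperature, which prevents decarboxylation of the β-resorcylic acid on warming.

Step 2
Reactants: 2 benzyl 2,4-bis(benzyloxy)-6-methylbenzoate
Product: 3 2,4-bis(benzyloxy)-6-methylbenzoic acid
Conditions: KOH, DMSO/H2O, 90 °C; then aq. HCl
Reagents that add atoms: potassium hydroxide, [K+].[OH-]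
Why: Saponification of the hindered 2,6-disubstituted benzoate needs hot KOH in aqueous DMSO, conditions under which the aryl benzyl ethers are inert.

Step 3
Reactants: 3 2,4-bis(benzyloxy)-6-methylbenzoic acid; 4 methyl acetoacetate
Product: 6 methyl (E)-3-[2,4-bis(benzyloxy)-6-methylbenzoyloxy]but-2-enoate, via acid chloride 5 (not isolated)
Conditions: (COCl)2, DMF (cat.), CH2Cl2, 0 °C to rt, concentrate; then 4, Et3N, DMPU/CH2Cl2, 0 °C to rt
Reagents that add atoms: none
Why: Vilsmeier-type chlorination gives the aroyl chloride, whose 2,6-disubstitution and acylium character direct the triethylammonium enolate of 4 in a polar aprotic medium to react through oxygen (enol ester formation of a β-keto ester) rather than through carbon.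

Step 4
Reactants: 6 methyl (E)-3-[2,4-bis(benzyloxy)-6-methylbenzoyloxy]but-2-enoate
Product: 7 (1E)-3-[2,4-bis(benzyloxy)-6-methylbenzoyloxy]-1-methoxy-1-(tert-butyldimethylsilyloxy)buta-1,3-diene
Conditions: LiN(iPr)2 (LDA, 1.1 equiv), TBSCl, DMPU, THF, −78 °C to rt (internal quench); non-aqueous work-up, used crude
Reagents that add atoms: tert-butyldimethylsilyl chloride, CC(C)(C)[Si](C)(C)Cl
Why: γ-Deprotonation of the β-acyloxy enoate and O-silylation of the extended enolate, as in the preparation of Chan- and Brassard-type dienes; the internal quench keeps the free dienolate short-lived and the 2,6-disubstituted aroate is shielded from the amide base.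

Step 5
Reactants: 1 orsellinic acid
Product: 8 benzyl 2,4-dihydroxy-6-methylbenzoate
Conditions: BnBr (1.05 equiv), KHCO3, DMF, rt
Reagents that add atoms: benzyl bromide, BrCc1ccccc1
Why: SN2 alkylation of the carboxylate only, since KHCO3 deprotonates the acid but not the phenols.

Step 6
Reactants: 8 benzyl 2,4-dihydroxy-6-methylbenzoate
Product: 9 benzyl 4-(allyloxy)-2-hydroxy-6-methylbenzoate
Conditions: allyl bromide (1.1 equiv), K2CO3, acetone, rt to 40 °C
Reagents that add atoms: allyl bromide, C=CCBr
Why: Williamson etherification selective for the 4-OH, which is the more acidic hydroxyl and is not held in the hydrogen bond that the 2-OH makes to the ester carbonyl.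

Step 7
Reactants: 9 benzyl 4-(allyloxy)-2-hydroxy-6-methylbenzoate
Product: 10 benzyl 4-(allyloxy)-2-methoxy-6-methylbenzoate
Conditions: MeI, K2CO3, DMF, 50 °C
Reagents that add atoms: iodomethane, CI
Why: Williamson methylation of the remaining hydrogen-bonded 2-OH under more forcing conditions; the benzyl ester and allyl ether are inert.

Step 8
Reactants: 10 benzyl 4-(allyloxy)-2-methoxy-6-methylbenzoate
Product: 11 benzyl 4-hydroxy-2-methoxy-6-methylbenzoate
Conditions: Pd(PPh3)4 (cat.), morpholine, THF, rt
Reagents that add atoms: none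
Why: Tsuji–Trost deallylation, in which zerovalent palladium ionises the allyl aryl ether and morpholine traps the π-allyl complex, leaving the benzyl ester and methyl ether untouched.

Step 9
Reactants: 11 benzyl 4-hydroxy-2-methoxy-6-methylbenzoate; 12 but-2-ynoic acid
Product: 13 benzyl 4-(but-2-ynoyloxy)-2-methoxy-6-methylbenzoate
Conditions: DCC, DMAP (cat.), CH2Cl2, 0 °C
Reagents that add atoms: none
Why: Steglich esterification of the phenol under near-neutral conditions at 0 °C, with little DMAP so that the ynoate is not isomerised to the allenoate.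

Step 10
Reactants: 7 (1E)-3-[2,4-bis(benzyloxy)-6-methylbenzoyloxy]-1-methoxy-1-(tert-butyldimethylsilyloxy)buta-1,3-diene; 13 benzyl 4-(but-2-ynoyloxy)-2-methoxy-6-methylbenzoate
Product: 15 benzyl 4-{[4-{[2,4-bis(benzyloxy)-6-methylbenzoyl]oxy}-2-(tert-butyldimethylsilyloxy)-6-methylbenzoyl]oxy}-2-methoxy-6-methylbenzoate, via cyclohexa-1,4-diene cycloadduct 14 (not isolated)
Conditions: 7 (2 equiv), PhMe, 120 °C, sealed tube; then PPTS (cat.), CH2Cl2, rt
Reagents that add atoms: none
Why: The C4 methylene terminus of diene 7 carries the largest HOMO coefficient, because the two C1 oxygens and the C3 acyloxy group all donate towards it; it bonds to the methyl-bearing β-carbon of ynoate 13 while the ketal carbon C1 bonds to the α-carbon, in an asynchronous normal-electron-demand Diels–Alder reaction that forms C5'–C6' and C1'–C2'. Ring B closes in this single intermolecular (4+2) cycloaddition as cyclohexa-1,4-diene 14, whose only stereocentre (the C2' ketal carbon, racemic) disappears when C2' becomes aromatic. Loss of methanol across C2'/C5' then aromatises ring B, thermally and, where needed, completed by the trace of PPTS. Methanol should leave rather than silanol because the methoxy oxygen is the more basic one and takes the proton; cleavage of the O–Si bond instead would only give the C2' ketone and hence free phenol 16, which rejoins the route. The closest known reaction type is the cycloaddition of 1-alkoxy-1-silyloxy-3-oxybuta-1,3-dienes (Chan- and Brassard-type dienes) with alkynoates and quinones, which gives resorcylates and peri-hydroxyquinones with this regiochemistry and this loss of alcohol. The step needs only regioselectivity, which the matched polarisation of both partners should secure; the hindered C1' carbonyl enters as an unhindered ynoate ester and the ring A ester already sits on the enol oxygen, so neither depside bond is made by acylation with a 2,6-disubstituted benzoic acid at this stage.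

Step 11
Reactants: 15 silyl-protected tridepside
Product: 16 benzyl 4-{[4-{[2,4-bis(benzyloxy)-6-methylbenzoyl]oxy}-2-hydroxy-6-methylbenzoyl]oxy}-2-methoxy-6-methylbenzoate
Conditions: TBAF, AcOH, THF, 0 °C
Reagents that add atoms: none
Why: Fluoride cleaves the aryl silyl ether through Si–F bond formation, and acetic acid buffers the phenoxide so that the two aryl ester links are not transesterified.

Step 12
Reactants: 16 benzyl 4-{[4-{[2,4-bis(benzyloxy)-6-methylbenzoyl]oxy}-2-hydroxy-6-methylbenzoyl]oxy}-2-methoxy-6-methylbenzoate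
Product: 17 4-{[4-(2,4-dihydroxy-6-methylbenzoyloxy)-2-hydroxy-6-methylbenzoyl]oxy}-2-methoxy-6-methylbenzoic acid (target, CNP0283563.0)
Conditions: H2 (1 atm), 10% Pd/C, EtOAc, rt
Reagents that add atoms: none
Why: Hydrogenolysis removes the two benzyl ethers and the benzyl ester in one operation in a non-nucleophilic solvent; the aryl esters have no benzylic C–O bond and should stay intact.

**Compound list**
1 | orsellinic acid (2,4-dihydroxy-6-methylbenzoic acid) | Cc1cc(O)cc(O)c1C(=O)O | starting material
2 | benzyl 2,4-bis(benzyloxy)-6-methylbenzoate | Cc1cc(OCc2ccccc2)cc(OCc2ccccc2)c1C(=O)OCc1ccccc1 | intermediate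
3 | 2,4-bis(benzyloxy)-6-methylbenzoic acid | Cc1cc(OCc2ccccc2)cc(OCc2ccccc2)c1C(=O)O | intermediate
4 | methyl acetoacetate | CC(=O)CC(=O)OC | starting material
5 | 2,4-bis(benzyloxy)-6-methylbenzoyl chloride (not isolated) | Cc1cc(OCc2ccccc2)cc(OCc2ccccc2)c1C(=O)Cl | intermediate
6 | methyl (E)-3-[2,4-bis(benzyloxy)-6-methylbenzoyloxy]but-2-enoate | C/C(OC(=O)c1c(C)cc(OCc2ccccc2)cc1OCc1ccccc1)=C\C(=O)OC | intermediate
7 | (1E)-3-[2,4-bis(benzyloxy)-6-methylbenzoyloxy]-1-methoxy-1-(tert-butyldimethylsilyloxy)buta-1,3-diene | C=C(OC(=O)c1c(C)cc(OCc2ccccc2)cc1OCc1ccccc1)/C=C(\OC)O[Si](C)(C)C(C)(C)C | intermediate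
8 | benzyl 2,4-dihydroxy-6-methylbenzoate | Cc1cc(O)cc(O)c1C(=O)OCc1ccccc1 | intermediate
9 | benzyl 4-(allyloxy)-2-hydroxy-6-methylbenzoate | C=CCOc1cc(C)c(C(=O)OCc2ccccc2)c(O)c1 | intermediate
10 | benzyl 4-(allyloxy)-2-methoxy-6-methylbenzoate | C=CCOc1cc(C)c(C(=O)OCc2ccccc2)c(OC)c1 | intermediate
11 | benzyl 4-hydroxy-2-methoxy-6-methylbenzoate | COc1cc(O)cc(C)c1C(=O)OCc1ccccc1 | intermediate
12 | but-2-ynoic acid | CC#CC(=O)O | starting material
13 | benzyl 4-(but-2-ynoyloxy)-2-methoxy-6-methylbenzoate | CC#CC(=O)Oc1cc(C)c(C(=O)OCc2ccccc2)c(OC)c1 | intermediate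
14 | benzyl 4-{[4-{[2,4-bis(benzyloxy)-6-methylbenzoyl]oxy}-6-methoxy-2-methyl-6-(tert-butyldimethylsilyloxy)cyclohexa-1,4-diene-1-carbonyl]oxy}-2-methoxy-6-methylbenzoate (racemic, not isolated) | COC1(O[Si](C)(C)C(C)(C)C)C=C(OC(=O)c2c(C)cc(OCc3ccccc3)cc2OCc2ccccc2)CC(C)=C1C(=O)Oc1cc(C)c(C(=O)OCc2ccccc2)c(OC)c1 | intermediate
15 | benzyl 4-{[4-{[2,4-bis(benzyloxy)-6-methylbenzoyl]oxy}-2-(tert-butyldimethylsilyloxy)-6-methylbenzoyl]oxy}-2-methoxy-6-methylbenzoate | COc1cc(OC(=O)c2c(C)cc(OC(=O)c3c(C)cc(OCc4ccccc4)cc3OCc3ccccc3)cc2O[Si](C)(C)C(C)(C)C)cc(C)c1C(=O)OCc1ccccc1 | intermediate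
16 | benzyl 4-{[4-{[2,4-bis(benzyloxy)-6-methylbenzoyl]oxy}-2-hydroxy-6-methylbenzoyl]oxy}-2-methoxy-6-methylbenzoate | COc1cc(OC(=O)c2c(C)cc(OC(=O)c3c(C)cc(OCc4ccccc4)cc3OCc3ccccc3)cc2O)cc(C)c1C(=O)OCc1ccccc1 | intermediate
17 | 4-{[4-(2,4-dihydroxy-6-methylbenzoyloxy)-2-hydroxy-6-methylbenzoyl]oxy}-2-methoxy-6-methylbenzoic acid | COc1cc(OC(=O)c2c(C)cc(OC(=O)c3c(C)cc(O)cc3O)cc2O)cc(C)c1C(=O)O | target

**Step count**
Total: 12 steps. Longest linear sequence: 8 steps (steps 5, 6, 7, 8, 9, 10, 11, 12).

**Steps most likely to fail**

1. Step 10 (key step). The C3 acyloxy group donates less than a silyloxy group and the ynoate is β-substituted, so cycloaddition may be slower than thermal decay of the diene (silyl migration from oxygen to carbon, hydrolysis). The elimination could also expel the silyloxy group and leave a C2' methyl ether. Fallback, setting out from 13 and returning at 16: ynoate 13 would be heated in toluene with purchased 1-methoxy-1,3-bis(trimethylsilyloxy)buta-1,3-diene, a much more electron-rich diene of the same type. This should give the cycloadduct benzyl 4-{[6-methoxy-2-methyl-4,6-bis(trimethylsilyloxy)cyclohexa-1,4-diene-1-carbonyl]oxy}-2-methoxy-6-methylbenzoate F1, which is not isolated. Dilute HCl in THF should strip methanol and both trimethylsilyl groups from it to give the ring B–ring C didepside benzyl 4-(2,4-dihydroxy-6-methylbenzoyloxy)-2-methoxy-6-methylbenzoate F2. Its free 4'-OH (the 2'-OH is hydrogen-bonded to the ester carbonyl) would then be acylated selectively with acid chloride 5, made from 3 as in step 3, using Et3N in CH2Cl2, which gives 16 directly.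

2. Step 4. The extended enolate may expel the aroate to form an allenoate, deprotonation may occur at the benzylic methyl of ring A, or the ketene acetal may hydrolyse during isolation. Fallback, setting out from 5 and returning at 16, with no cycloaddition: acid chloride 5 (from 3 as in step 3) would acylate the 4-OH of purchased 2,4-dihydroxy-6-methylbenzaldehyde (Et3N, CH2Cl2) to give 4-formyl-3-hydroxy-5-methylphenyl 2,4-bis(benzyloxy)-6-methylbenzoate F3. Lindgren oxidation (NaClO2, sulfamic acid, aqueous dioxane) would convert the aldehyde into 4-[2,4-bis(benzyloxy)-6-methylbenzoyloxy]-2-hydroxy-6-methylbenzoic acid F4. This acid would be condensed with phenol 11 using trifluoroacetic anhydride in toluene at rt, the classical depside esterification, to give 16.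

3. Step 3. Attack of the enolate through carbon, or sluggish reaction of the hindered acid chloride, may give the C-aroyl β-keto ester or a mixture. Fallback, setting out from 3 and returning at 7: acid 3 would be added in Markovnikov fashion to purchased methyl but-3-ynoate with [RuCl2(p-cymene)]2, tri(2-furyl)phosphine and Na2CO3 in toluene at 50 °C (metal-catalysed hydro-acyloxylation of a terminal alkyne). This should give methyl 3-[2,4-bis(benzyloxy)-6-methylbenzoyloxy]but-3-enoate F5, the deconjugated isomer of 6. Its acidic α-CH2 would be deprotonated and O-silylated (LiN(iPr)2, TBSCl, DMPU, THF, −78 °C) to give the same diene 7.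

**Further compounds**
F1 | step 10 | benzyl 4-{[6-methoxy-2-methyl-4,6-bis(trimethylsilyloxy)cyclohexa-1,4-diene-1-carbonyl]oxy}-2-methoxy-6-methylbenzoate (racemic) | COC1(O[Si](C)(C)C)C=C(O[Si](C)(C)C)CC(C)=C1C(=O)Oc1cc(C)c(C(=O)OCc2ccccc2)c(OC)c1
F2 | step 10 | benzyl 4-(2,4-dihydroxy-6-methylbenzoyloxy)-2-methoxy-6-methylbenzoate | COc1cc(OC(=O)c2c(C)cc(O)cc2O)cc(C)c1C(=O)OCc1ccccc1
F3 | step 4 | 4-formyl-3-hydroxy-5-methylphenyl 2,4-bis(benzyloxy)-6-methylbenzoate | Cc1cc(OC(=O)c2c(C)cc(OCc3ccccc3)cc2OCc2ccccc2)cc(O)c1C=O
F4 | step 4 | 4-[2,4-bis(benzyloxy)-6-methylbenzoyloxy]-2-hydroxy-6-methylbenzoic acid | Cc1cc(OC(=O)c2c(C)cc(OCc3ccccc3)cc2OCc2ccccc2)cc(O)c1C(=O)O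
F5 | step 3 | methyl 3-[2,4-bis(benzyloxy)-6-methylbenzoyloxy]but-3-enoate | C=C(CC(=O)OC)OC(=O)c1c(C)cc(OCc2ccccc2)cc1OCc1ccccc1
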